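A slow feed of one equivalent tempts me to read the end of the feed as the end of the reaction. Here Q is dosed over 3.0 h into Z and the base E, and I want to know how much Z has reacted when the feed stops, at three levels of E.

| setting | ash | larch | Sunday's | Saturday's | Monday's |
|---|---|---|---|---|---|
| Z | 0.031 M | 0.031 M | 0.031 M | 0.031 M | 0.031 M |
| Q | 0.031 M (fed, over 3.0 h) | 0.031 M (fed, over 3.0 h) | 0.0310 M (fed, over 3.0 h) | 0.0310 M (fed, over 3.0 h) | 0.0310 M (fed, over 3.0 h) |
| E | 0.059 M | 0.11 M | 0.0700 M | 0.100 M | 0.0460 M |
| remark | run made earlier; the fed solution adds 0.25 times the starting volume | run made earlier; the fed solution adds 0.25 times the starting volume | the fed solution adds 0.25 times the starting volume | the fed solution adds 0.25 times the starting volume | the fed solution adds 0.25 times the starting volume |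
| time |  |  | 3.0 h | 3.0 h | 3.0 h |

- ash (time / min: Z / %, J / %): 12.0: 98.8, 1.2; 25.0: 98.1, 0; 40.0: 98.5, 4.0; 50.0: 96.1, 3.5; 60.0: 96.7, 5.0; 80.0: 89.8, 10.9; 90.0: 88.5, 9.8
- larch (time / min: Z / %, J / %): 12.0: 100.4, 0; 25.0: 97.4, 0; 40.0: 99.0, 4.3; 50.0: 96.7, 3.8; 60.0: 93.7, 6.6; 80.0: 91.9, 9.1; 90.0: 88.3, 12.0

(each reading ± 1 percentage point)

- part of the Z that has reacted at the end, Sunday's
- part of the Z that has reacted at the end, Saturday's
- part of the Z that has reacted at the end, Monday's
- what raising the concentration of E from its lowest to its highest value here does to the part of the Z that has reacted (changes below 5 percentage points count as none) (it falls / it rises / no change)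

- every charge counts on the volume at the start, and the solution that is fed holds the whole dose

Two numbers do not seem to go together. At 90.0 min, half of the Q has entered in the ash and larch runs, yet J reads 9.8 % and 12.0 %. Z reads 88.5 % and 88.3 %, so the low J is no gap in the balance. On the mean of the two runs, about 39.1 % of the charge of Q has entered without reacting, which is accumulation in the usual word.

To measure this, I divide the rate at which J forms by the rate at which Q enters, so that time drops out. Z and Q are charged equally, so a point of J is a point of Q. Between 60.0 min and 90.0 min, mean J climbs by 5.1 percentage points, uncertain by about 1 point, while 16.7 % of the Q enters. So the keep-up ratio, moles of J made per mole of Q fed, stands at 0.306. Since this is below one, Q is entering faster than it is used. Held at that value for the rest of the feed, the ratio gives me 26.2 % of J at the end. I take that as a low estimate, not a bound, because Q is entering faster than it is used, so the unused Q is still growing. The ash and larch runs, at 0.059 M and 0.11 M of E, keep pace within the scatter, so I expect little from E.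

The forecast gives 35 % for Sunday's, 35 % for Saturday's and 34 % for Monday's, with no change as the trend, holding that “the reaction is kinetically limited and Q accumulates”. These values stand above my low estimate.

The flasks give 32.6 % for Sunday's, 32.9 % for Saturday's and 32.1 % for Monday's, a change of 0.8 points across the range of E, so the trend is no change and the forecast holds.

    E ⇌ D (K = 0.500, k = 0.340 /h)
    Q + L ⇌ X, settled at all times (K = 39000 /M)
    L + E ⇌ G, settled at all times (K = 75000 /M)
    Z + Q → L + J (k = 14.0 /M/h)

The keep-up ratio read as 0.306 from the earlier runs between 60.0 min and 90.0 min stands at 0.412 over the second half of Monday's feed, and 59 % of the charged Q is still free at its end. Over the whole of Monday's feed the ratio is 0.321. With Z raised to 0.053 M in the neighbour of Monday's, the part of Z reacted is lower, at 26.8 %. Its ratio over the whole feed is higher, at 0.458, and 44 % of its Q stays free.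

(All runs were computed with constants of no real substance; scatter was added.)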